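**Plan**

- Retrosynthesis: the three aryl silyl ethers and the C9'–O coumarate bond are cut last. The C9 CH2OH is traced to a Weinreb amide made by opening the lactone of a bis-silylated α-conidendrin, whose ring ties C9 (C=O) to O–C9' and so tells the two arms apart.
- Ring B is then cut at C3–C4 and C1–C8a in a [3+3] sense, giving a vanillyl acetate and the silyl ketene acetal of a β-(α-silyloxybenzyl)-γ-butyrolactone. That lactone is cut at C1–C2 by an aldol.
- Enabling feature: C4 (the ring-B CH2) is para to the ring-A phenol oxygen, and C1 is the benzylic carbon of the pendant 4-hydroxy-3-methoxyphenyl ring, so both can be oxygen-stabilised cations. C8a is para to the C6 methoxy group and C3 is α to the C9 carbonyl, so ring A/C4 and C3–C2–C1 are two matched 1,3-ambiphiles.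
- Forward: vanillin supplies both guaiacyl units; aldol (C1–C2), reductive lactonisation (temporary butyrolactone), one-flask ring-B annulation, lactone opening, esterification, amide reduction, desilylation.
- Stereochemistry: C2 from the auxiliary-controlled syn-aldol, C3 from anti attack on the 4-substituted dihydrofuran (trans lactone), C1 from the trans-selective Friedel–Crafts closure; the aldol carbinol centre is sacrificed.

Key step: step 9

Numbering used in the text: tetralin C1 (aryl-bearing) to C4 (CH2), ring fusion C4a/C8a; C9 is the carbon on C3, C9' the carbon on C2.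
Assumption: aldol adduct 6 survives a neutral work-up as the open hydroxy ester and is silylated at once.

**Route**

Step 1
Reactants: 1 vanillin
Product: 2 3-methoxy-4-(triisopropylsilyloxy)benzaldehyde
Conditions: TIPSCl, imidazole, DMF, rt
Reagents that add atoms: triisopropylsilyl chloride, CC(C)[Si](Cl)(C(C)C)C(C)C
Why: Standard silylation of a phenol; the hindered aryl TIPS ether should survive all later basic, hydridic and Lewis acidic steps.

Step 2
Reactants: 3 (S)-4-benzyl-2-oxazolidinone; 4 methyl 4-chloro-4-oxobutanoate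
Product: 5 methyl 4-[(S)-4-benzyl-2-oxooxazolidin-3-yl]-4-oxobutanoate
Conditions: n-BuLi, THF, −78 °C; then 4, −78 → 0 °C
Reagents that add atoms: none
Why: N-Acylation of the lithiated oxazolidinone by the acid chloride, which reacts far faster than the methyl ester.

Step 3
Reactants: 5 imide; 2 aldehyde
Product: 6 methyl (3S,4S)-3-[(S)-4-benzyl-2-oxooxazolidine-3-carbonyl]-4-hydroxy-4-[3-methoxy-4-(triisopropylsilyloxy)phenyl]butanoate
Conditions: Bu2BOTf, i-Pr2NEt, CH2Cl2, −78 → 0 °C; 2, −78 → 0 °C; pH 7 buffer, MeOH, H2O2, 0 °C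
Reagents that add atoms: none
Why: Evans syn-aldol: the Z boron enolate of the imide reacts through a chair transition state on the face away from the auxiliary benzyl group, which sets the future C2 (and a C1 carbinol centre that is erased later).

Step 4
Reactants: 6 aldol adduct
Product: 7 methyl (3S,4S)-3-[(S)-4-benzyl-2-oxooxazolidine-3-carbonyl]-4-(tert-butyldimethylsilyloxy)-4-[3-methoxy-4-(triisopropylsilyloxy)phenyl]butanoate
Conditions: TBSOTf, 2,6-lutidine, CH2Cl2, −78 → 0 °C
Reagents that add atoms: tert-butyldimethylsilyl triflate, CC(C)(C)[Si](C)(C)OS(=O)(=O)C(F)(F)F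
Why: Silylation of the secondary benzylic alcohol blocks its lactonisation onto the ester and installs the leaving group for the later C1 cation.

Step 5
Reactants: 7 silyl ether
Product: 9 (R)-4-{(S)-(tert-butyldimethylsilyloxy)[3-methoxy-4-(triisopropylsilyloxy)phenyl]methyl}dihydrofuran-2(3H)-one, via hydroxy ester 8 (not isolated)
Conditions: NaBH4, THF/H2O, 0 °C → rt; then PPTS (cat.), toluene, 60 °C
Reagents that add atoms: none
Why: Borohydride in wet THF should reduce the activated imide carbonyl to the primary alcohol (auxiliary released) while sparing the methyl ester, and the γ-hydroxy ester then closes to the butyrolactone without touching a stereocentre.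

Step 6
Reactants: 9 lactone
Product: 10 (R)-3-{(S)-(tert-butyldimethylsilyloxy)[3-methoxy-4-(triisopropylsilyloxy)phenyl]methyl}-5-(trimethylsilyloxy)-2,3-dihydrofuran
Conditions: LDA, TMSCl (in situ), THF, −78 °C; non-aqueous work-up, used crude
Reagents that add atoms: chlorotrimethylsilane, C[Si](C)(C)Cl
Why: Kinetic deprotonation of the only α-CH2 of the lactone with internal O-silylation gives the cyclic silyl ketene acetal.

Step 7
Reactants: 2 aldehyde
Product: 11 [3-methoxy-4-(triisopropylsilyloxy)phenyl]methanol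
Conditions: NaBH4, MeOH, 0 °C
Reagents that add atoms: none
Why: Plain borohydride reduction of an aryl aldehyde.

Step 8
Reactants: 11 benzyl alcohol
Product: 12 3-methoxy-4-(triisopropylsilyloxy)benzyl acetate
Conditions: Ac2O, pyridine, DMAP (cat.), CH2Cl2, 0 °C → rt
Reagents that add atoms: acetic anhydride, CC(=O)OC(C)=O
Why: Acetylation gives a bench-stable precursor that ionises only when a silyl triflate is added.

Step 9
Reactants: 10 silyl ketene acetal; 12 benzyl acetate
Product: 14 (3aR,9S,9aR)-6-methoxy-9-[3-methoxy-4-(triisopropylsilyloxy)phenyl]-7-(triisopropylsilyloxy)-3a,4,9,9a-tetrahydronaphtho[2,3-c]furan-3(1H)-one (bis-TIPS ether of α-conidendrin), via trans-benzylated lactone 13 (not isolated)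
Conditions: TMSOTf (0.3 equiv), CH2Cl2, −78 °C, then 0 °C → rt; aq. NaHCO3
Reagents that add atoms: none
Why: Proposed new method: catalytic TMSOTf should ionise acetate 12 to the para-silyloxy-stabilised benzyl cation, which ketene acetal 10 captures at the lactone α-carbon (C3) to give 13 and regenerate the silyl triflate; on warming, the same acid should ionise the secondary benzylic silyl ether at C1 (a quinone-methide-like cation of the pendant guaiacyl ring) and the newly attached ring A closes onto it. The closest known reaction types are the SN1 (Mukaiyama-type) benzylation of silyl ketene acetals and the acid-induced Friedel–Crafts cyclisation of 7'-oxygenated dibenzylbutyrolactones to aryltetralin lactones, merged here into one formal [3+3] annulation of two 1,3-ambiphiles. The single new ring (ring B) closes as a six-membered cation–arene cyclisation, 6-exo-tet with respect to the departing silyloxy group, through the arene carbon para to the methoxy group. C3 is set by approach of the cation anti to the bulky substituent on the neighbouring ring carbon of the dihydrofuran (trans lactone), and C1 by a chair-like closure that places the aryl group pseudo-equatorial and trans to C2 on the trans-fused lactone; the configuration of the silyloxy-bearing carbon of 10 is erased. The step needs C-benzylation to outrun arene self-condensation (secured by the much higher π-nucleophilicity of the ketene acetal), acetate ionisation before silyl ether ionisation (secured by the temperature programme), and para-to-OMe regioselectivity (secured by the silylated ring-A phenol and the ring size).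

Step 10
Reactants: 14 lactone
Product: 15 (2R,3R,4S)-3-(hydroxymethyl)-N,7-dimethoxy-N-methyl-4-[3-methoxy-4-(triisopropylsilyloxy)phenyl]-6-(triisopropylsilyloxy)-1,2,3,4-tetrahydronaphthalene-2-carboxamide
Conditions: MeNH(OMe)·HCl, AlMe3, CH2Cl2, 0 °C → rt
Reagents that add atoms: N,O-dimethylhydroxylamine hydrochloride, CNOC.Cl
Why: Weinreb aminolysis of a lactone with the aluminium amide opens the strained trans-fused ring, frees only the C9' hydroxyl and leaves C9 as a selectively reducible amide.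

Step 11
Reactants: 16 p-coumaric acid
Product: 18 (E)-3-[4-(triisopropylsilyloxy)phenyl]prop-2-enoic acid, via bis-silylated coumarate 17 (not isolated)
Conditions: TIPSCl (2.2 equiv), imidazole, DMF, rt; then K2CO3, THF/MeOH/H2O, 0 °C; 1 M HCl
Reagents that add atoms: triisopropylsilyl chloride, CC(C)[Si](Cl)(C(C)C)C(C)C
Why: Exhaustive silylation followed by mild hydrolysis, which should cleave the labile silyl ester and leave the aryl silyl ether.

Step 12
Reactants: 15 hydroxy amide; 18 acid
Product: 19 [(1S,2R,3R)-3-[methoxy(methyl)carbamoyl]-6-methoxy-1-[3-methoxy-4-(triisopropylsilyloxy)phenyl]-7-(triisopropylsilyloxy)-1,2,3,4-tetrahydronaphthalen-2-yl]methyl (E)-3-[4-(triisopropylsilyloxy)phenyl]prop-2-enoate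
Conditions: EDC·HCl, DMAP, CH2Cl2, 0 °C → rt
Reagents that add atoms: none
Why: Steglich-type carbodiimide esterification of the only free (primary) hydroxyl under non-epimerising conditions.

Step 13
Reactants: 19 amide ester
Product: 21 [(1S,2R,3R)-3-(hydroxymethyl)-6-methoxy-1-[3-methoxy-4-(triisopropylsilyloxy)phenyl]-7-(triisopropylsilyloxy)-1,2,3,4-tetrahydronaphthalen-2-yl]methyl (E)-3-[4-(triisopropylsilyloxy)phenyl]prop-2-enoate, via aldehyde 20 (not isolated)
Conditions: Cp2Zr(H)Cl, THF, rt; then H2O/MeOH, NaBH4, 0 °C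
Reagents that add atoms: none
Why: Schwartz reagent should reduce the tertiary amide to the aldehyde through a stable zirconated hemiaminal while tolerating the ester, and borohydride then reduces the aldehyde but not the enoate.

Step 14
Reactants: 21 tris-silyl ether
Product: 22 [(1S,2R,3R)-7-hydroxy-1-(4-hydroxy-3-methoxyphenyl)-3-(hydroxymethyl)-6-methoxy-1,2,3,4-tetrahydronaphthalen-2-yl]methyl (E)-3-(4-hydroxyphenyl)prop-2-enoate (target)
Conditions: TBAF, AcOH (1:1), THF, 0 °C → rt
Reagents that add atoms: none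
Why: Fluoride cleaves the three aryl silyl ethers, and the acetic acid buffer should keep the phenoxides from attacking the coumarate ester.

**Compound list**

1 | vanillin (4-hydroxy-3-methoxybenzaldehyde) | COc1cc(C=O)ccc1O | starting material
2 | 3-methoxy-4-(triisopropylsilyloxy)benzaldehyde | COc1cc(C=O)ccc1O[Si](C(C)C)(C(C)C)C(C)C | intermediate
3 | (S)-4-benzyl-2-oxazolidinone | O=C1OC[C@H](Cc2ccccc2)N1 | starting material
4 | methyl 4-chloro-4-oxobutanoate | COC(=O)CCC(Cl)=O | starting material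
5 | methyl 4-[(S)-4-benzyl-2-oxooxazolidin-3-yl]-4-oxobutanoate | COC(=O)CCC(=O)N1[C@@H](Cc2ccccc2)COC1=O | intermediate
6 | methyl (3S,4S)-3-[(S)-4-benzyl-2-oxooxazolidine-3-carbonyl]-4-hydroxy-4-[3-methoxy-4-(triisopropylsilyloxy)phenyl]butanoate | COC(=O)C[C@@H]([C@H](O)c1ccc(O[Si](C(C)C)(C(C)C)C(C)C)c(OC)c1)C(=O)N1[C@@H](Cc2ccccc2)COC1=O | intermediate
7 | methyl (3S,4S)-3-[(S)-4-benzyl-2-oxooxazolidine-3-carbonyl]-4-(tert-butyldimethylsilyloxy)-4-[3-methoxy-4-(triisopropylsilyloxy)phenyl]butanoate | COC(=O)C[C@@H]([C@H](O[Si](C)(C)C(C)(C)C)c1ccc(O[Si](C(C)C)(C(C)C)C(C)C)c(OC)c1)C(=O)N1[C@@H](Cc2ccccc2)COC1=O | intermediate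
8 | methyl (3R,4S)-4-(tert-butyldimethylsilyloxy)-3-(hydroxymethyl)-4-[3-methoxy-4-(triisopropylsilyloxy)phenyl]butanoate | COC(=O)C[C@H](CO)[C@H](O[Si](C)(C)C(C)(C)C)c1ccc(O[Si](C(C)C)(C(C)C)C(C)C)c(OC)c1 | intermediate
9 | (R)-4-{(S)-(tert-butyldimethylsilyloxy)[3-methoxy-4-(triisopropylsilyloxy)phenyl]methyl}dihydrofuran-2(3H)-one | O=C1C[C@@H]([C@H](O[Si](C)(C)C(C)(C)C)c2ccc(O[Si](C(C)C)(C(C)C)C(C)C)c(OC)c2)CO1 | intermediate
10 | (R)-3-{(S)-(tert-butyldimethylsilyloxy)[3-methoxy-4-(triisopropylsilyloxy)phenyl]methyl}-5-(trimethylsilyloxy)-2,3-dihydrofuran | C[Si](C)(C)OC1=C[C@@H]([C@H](O[Si](C)(C)C(C)(C)C)c2ccc(O[Si](C(C)C)(C(C)C)C(C)C)c(OC)c2)CO1 | intermediate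
11 | [3-methoxy-4-(triisopropylsilyloxy)phenyl]methanol | COc1cc(CO)ccc1O[Si](C(C)C)(C(C)C)C(C)C | intermediate
12 | 3-methoxy-4-(triisopropylsilyloxy)benzyl acetate | COc1cc(COC(C)=O)ccc1O[Si](C(C)C)(C(C)C)C(C)C | intermediate
13 | (3R,4R)-3-[3-methoxy-4-(triisopropylsilyloxy)benzyl]-4-{(S)-(tert-butyldimethylsilyloxy)[3-methoxy-4-(triisopropylsilyloxy)phenyl]methyl}dihydrofuran-2(3H)-one (trans) | O=C1[C@H](Cc2ccc(O[Si](C(C)C)(C(C)C)C(C)C)c(OC)c2)[C@@H]([C@H](O[Si](C)(C)C(C)(C)C)c2ccc(O[Si](C(C)C)(C(C)C)C(C)C)c(OC)c2)CO1 | intermediate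
14 | (3aR,9S,9aR)-6-methoxy-9-[3-methoxy-4-(triisopropylsilyloxy)phenyl]-7-(triisopropylsilyloxy)-3a,4,9,9a-tetrahydronaphtho[2,3-c]furan-3(1H)-one (trans-fused lactone, aryl trans to the CH2O arm) | COc1cc([C@H]2c3cc(O[Si](C(C)C)(C(C)C)C(C)C)c(OC)cc3C[C@H]3C(=O)OC[C@H]23)ccc1O[Si](C(C)C)(C(C)C)C(C)C | intermediate
15 | (2R,3R,4S)-3-(hydroxymethyl)-N,7-dimethoxy-N-methyl-4-[3-methoxy-4-(triisopropylsilyloxy)phenyl]-6-(triisopropylsilyloxy)-1,2,3,4-tetrahydronaphthalene-2-carboxamide | COc1cc([C@H]2c3cc(O[Si](C(C)C)(C(C)C)C(C)C)c(OC)cc3C[C@@H](C(=O)N(C)OC)[C@@H]2CO)ccc1O[Si](C(C)C)(C(C)C)C(C)C | intermediate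
16 | p-coumaric acid ((E)-3-(4-hydroxyphenyl)prop-2-enoic acid) | OC(=O)/C=C/c1ccc(O)cc1 | starting material
17 | triisopropylsilyl (E)-3-[4-(triisopropylsilyloxy)phenyl]prop-2-enoate | CC(C)[Si](OC(=O)/C=C/c1ccc(O[Si](C(C)C)(C(C)C)C(C)C)cc1)(C(C)C)C(C)C | intermediate
18 | (E)-3-[4-(triisopropylsilyloxy)phenyl]prop-2-enoic acid | OC(=O)/C=C/c1ccc(O[Si](C(C)C)(C(C)C)C(C)C)cc1 | intermediate
19 | [(1S,2R,3R)-3-[methoxy(methyl)carbamoyl]-6-methoxy-1-[3-methoxy-4-(triisopropylsilyloxy)phenyl]-7-(triisopropylsilyloxy)-1,2,3,4-tetrahydronaphthalen-2-yl]methyl (E)-3-[4-(triisopropylsilyloxy)phenyl]prop-2-enoate | COc1cc([C@H]2c3cc(O[Si](C(C)C)(C(C)C)C(C)C)c(OC)cc3C[C@@H](C(=O)N(C)OC)[C@@H]2COC(=O)/C=C/c2ccc(O[Si](C(C)C)(C(C)C)C(C)C)cc2)ccc1O[Si](C(C)C)(C(C)C)C(C)C | intermediate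
20 | [(1S,2R,3R)-3-formyl-6-methoxy-1-[3-methoxy-4-(triisopropylsilyloxy)phenyl]-7-(triisopropylsilyloxy)-1,2,3,4-tetrahydronaphthalen-2-yl]methyl (E)-3-[4-(triisopropylsilyloxy)phenyl]prop-2-enoate | COc1cc([C@H]2c3cc(O[Si](C(C)C)(C(C)C)C(C)C)c(OC)cc3C[C@@H](C=O)[C@@H]2COC(=O)/C=C/c2ccc(O[Si](C(C)C)(C(C)C)C(C)C)cc2)ccc1O[Si](C(C)C)(C(C)C)C(C)C | intermediate
21 | [(1S,2R,3R)-3-(hydroxymethyl)-6-methoxy-1-[3-methoxy-4-(triisopropylsilyloxy)phenyl]-7-(triisopropylsilyloxy)-1,2,3,4-tetrahydronaphthalen-2-yl]methyl (E)-3-[4-(triisopropylsilyloxy)phenyl]prop-2-enoate | COc1cc([C@H]2c3cc(O[Si](C(C)C)(C(C)C)C(C)C)c(OC)cc3C[C@@H](CO)[C@@H]2COC(=O)/C=C/c2ccc(O[Si](C(C)C)(C(C)C)C(C)C)cc2)ccc1O[Si](C(C)C)(C(C)C)C(C)C | intermediate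
22 | [(1S,2R,3R)-7-hydroxy-1-(4-hydroxy-3-methoxyphenyl)-3-(hydroxymethyl)-6-methoxy-1,2,3,4-tetrahydronaphthalen-2-yl]methyl (E)-3-(4-hydroxyphenyl)prop-2-enoate | COc1cc([C@H]2c3cc(O)c(OC)cc3C[C@@H](CO)[C@@H]2COC(=O)/C=C/c2ccc(O)cc2)ccc1O | target

**Step count and risks**

Total step count: 14. Longest linear sequence: 10 steps (1, 3, 4, 5, 6, 9, 10, 12, 13, 14).

Steps most likely to fail:

1. Step 9 (Proposed new method). The secondary benzylic silyl ether of 10 may ionise before the acetate does, and the ketene acetal would then capture that cation within the molecule to give a cyclopropane. The ketene acetal may also be protodesilylated by adventitious acid, or the second ionisation may stall at 13. Fallback: the two bonds are made in separate known operations, setting out from lactone 9 and alcohol 11. Alcohol 11 is converted with CBr4/PPh3 (CH2Cl2, 0 °C) into 4-(bromomethyl)-2-methoxy-1-(triisopropylsilyloxy)benzene F1. The lithium enolate of 9 (LiHMDS, THF, −78 °C) is alkylated with F1 anti to the ring substituent to give the trans lactone 13, now isolated. Lactone 13 is cyclised with TFA in CH2Cl2 at 0 °C to 14, where the route is rejoined.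

2. Step 13. The zirconium hydride may add to or conjugatively reduce the cinnamate double bond, or attack the ester, so that the discrimination between amide and enoate is lost. Fallback: the aldehyde is unmasked without any hydride in the presence of the ester, setting out from lactone 14. DIBAL-H (CH2Cl2, −78 °C) gives the lactol (3aR,9S,9aR)-6-methoxy-9-[3-methoxy-4-(triisopropylsilyloxy)phenyl]-7-(triisopropylsilyloxy)-1,3,3a,4,9,9a-hexahydronaphtho[2,3-c]furan-3-ol F2. Propane-1,3-dithiol with BF3·OEt2 (CH2Cl2, −20 °C) opens it to the hydroxy dithiane {(1S,2R,3R)-3-(1,3-dithian-2-yl)-6-methoxy-1-[3-methoxy-4-(triisopropylsilyloxy)phenyl]-7-(triisopropylsilyloxy)-1,2,3,4-tetrahydronaphthalen-2-yl}methanol F3. Esterification with 18 (EDC·HCl, DMAP) gives the dithiane coumarate F4. MeI with CaCO3 in aqueous MeCN releases aldehyde 20, which is reduced with NaBH4 as in step 13 to 21.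

3. Step 5. Reduction may fail to distinguish imide from methyl ester, or the new primary alkoxide may take over the neighbouring silyl group so that the benzylic oxygen closes the wrong lactone. Fallback: setting out from 7, LiOH/H2O2 (THF/H2O, 0 °C) removes the auxiliary to give (2S,3S)-3-(tert-butyldimethylsilyloxy)-2-(2-methoxy-2-oxoethyl)-3-[3-methoxy-4-(triisopropylsilyloxy)phenyl]propanoic acid F5. BH3·SMe2 (THF, 0 °C) reduces the acid in the presence of the methyl ester, without a free alkoxide, to hydroxy ester 8, which is lactonised with PPTS to 9.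

Further compounds
F1 | step 9 | 4-(bromomethyl)-2-methoxy-1-(triisopropylsilyloxy)benzene | COc1cc(CBr)ccc1O[Si](C(C)C)(C(C)C)C(C)C
F2 | step 13 | (3aR,9S,9aR)-6-methoxy-9-[3-methoxy-4-(triisopropylsilyloxy)phenyl]-7-(triisopropylsilyloxy)-1,3,3a,4,9,9a-hexahydronaphtho[2,3-c]furan-3-ol (anomeric mixture) | COc1cc([C@H]2c3cc(O[Si](C(C)C)(C(C)C)C(C)C)c(OC)cc3C[C@H]3C(O)OC[C@H]23)ccc1O[Si](C(C)C)(C(C)C)C(C)C
F3 | step 13 | {(1S,2R,3R)-3-(1,3-dithian-2-yl)-6-methoxy-1-[3-methoxy-4-(triisopropylsilyloxy)phenyl]-7-(triisopropylsilyloxy)-1,2,3,4-tetrahydronaphthalen-2-yl}methanol | COc1cc([C@H]2c3cc(O[Si](C(C)C)(C(C)C)C(C)C)c(OC)cc3C[C@@H](C3SCCCS3)[C@@H]2CO)ccc1O[Si](C(C)C)(C(C)C)C(C)C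
F4 | step 13 | {(1S,2R,3R)-3-(1,3-dithian-2-yl)-6-methoxy-1-[3-methoxy-4-(triisopropylsilyloxy)phenyl]-7-(triisopropylsilyloxy)-1,2,3,4-tetrahydronaphthalen-2-yl}methyl (E)-3-[4-(triisopropylsilyloxy)phenyl]prop-2-enoate | COc1cc([C@H]2c3cc(O[Si](C(C)C)(C(C)C)C(C)C)c(OC)cc3C[C@@H](C3SCCCS3)[C@@H]2COC(=O)/C=C/c2ccc(O[Si](C(C)C)(C(C)C)C(C)C)cc2)ccc1O[Si](C(C)C)(C(C)C)C(C)C
F5 | step 5 | (2S,3S)-3-(tert-butyldimethylsilyloxy)-2-(2-methoxy-2-oxoethyl)-3-[3-methoxy-4-(triisopropylsilyloxy)phenyl]propanoic acid | COC(=O)C[C@@H]([C@H](O[Si](C)(C)C(C)(C)C)c1ccc(O[Si](C(C)C)(C(C)C)C(C)C)c(OC)c1)C(=O)O
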